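## Analysis of the target

The target 32 is a linear heptamer of the phlorotannin type: seven benzene rings (A to G in the order of the SMILES string) joined only by six diaryl ether oxygens, carrying seventeen free phenolic hydroxyls. It has no stereocentre, so only constitution has to be controlled. Rings A and E are phloroglucinol-type, rings B, D and F are 2,6-dihydroxy-1,4-dioxygenated, ring G is a 3,4,5-trihydroxyphenyl ether and ring C is pentaoxygenated. The free polyphenol, above all the vicinal triol arrays of ring C (C3 to C5) and ring G, oxidises readily in air, so every hydroxyl stays masked until the last step. The real difficulty is the ether bonds. Each of the six has one carbon flanked by two oxygen substituents (ring A C1, ring B C4, ring C C2, ring D C4, ring E C2, ring F C4). Two of them, B–C and D–E, carry a third ortho oxygen on the partner ring and are therefore tri-ortho-substituted ethers between electron-rich arenes, the worst case for metal-mediated coupling. The strategy rests on ring C, which has oxygen on five contiguous carbons (C1 ether to ring B, C2 ether to ring D, C3, C4 and C5 hydroxyl) and a single CH at C6. C2 to C5 map onto the four carbons of a squarate ester, and C1 (with the ring B oxygen) plus C6 map onto a 1-aryloxyvinyl unit, so ring C can be grown onto the hindered ring B oxygen instead of being coupled to it.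

## Retrosynthetic reasoning

**32 from 31.** All seventeen O–H bonds are traced back to O–methyl bonds. This gives air-stable intermediates that can be chromatographed, and methyl ethers survive every organometallic, copper-mediated and thermal step of the route. The forward reaction has to cleave seventeen aryl methyl ethers without touching the six diaryl ethers.

**31 from 18 and 30.** The C–O bond between the C2 oxygen of ring C and C1 of ring D is cut. Ring D C1 has two CH neighbours and is the only unhindered aryl carbon in the middle of the chain, so it is the best carbon to carry a bromide. The ring C oxygen is flanked on both sides and is better used as the nucleophile. The cut divides the molecule into a trimer phenol 18 and a tetramer bromide 30.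

**18 from 17, and 17 from 15 and 16.** The C2 oxygen of ring C is unmasked from its acetal only after ring A is in place, so that only one phenol is free at a time. Ring A is cut off at its C1–O bond and enters as the iodide 16; the ring B phenol of 15 has two CH neighbours and is a good copper nucleophile. This coupling puts the hindered partner on the halide side, so it is done on the small dimer 15, where 16 can be used in excess.

**15 from 14 and 13.** These are functional-group steps: the free C5 hydroxyl of 13 is methylated and the silyl group on the ring B oxygen is removed. They work without selectivity problems because 13 is formed with its two para oxygens already differentiated.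

**13 from 10 (key disconnection).** The C5–C6 bond of ring C is cut and the C2–C5 unit is folded back into a cyclobutenone. C2 to C5 of ring C are the four carbons of squarate 7; C1 and C6 are the two carbons of a vinyl group whose internal carbon already carries the ring B oxygen.
- The tri-ortho B–C ether is therefore never made by aryl coupling, and all five oxygens of ring C arrive in their final positions.
- The carbinol oxygen of 10 carries a methoxymethyl group. The C2 oxygen thus emerges protected and the C5 oxygen free; with both free, a selective monoalkylation of a hydroquinone would be needed.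

**10 from 6 and 7.** The bond between the carbinol carbon and the internal vinyl carbon is cut, giving the vinyllithium 8 (from vinyl ether 6) and squarate 7, with the alkoxide 9 capped in the same flask.
- The ring B oxygen at the para position carries a triisopropylsilyl group, not a benzyl group. A benzyl ether would add acidic benzylic hydrogens and would, together with the neighbouring methoxy group, activate the ring hydrogens for metalation.
- The bulky silyloxy group shields those ring hydrogens and does not direct lithiation.

**6 from 5, 5 from 3 and 4, 3 from 2, 2 from 1.** The hindered ring B oxygen forms its bond to an sp3 carbon of 4 by simple alkylation, which is insensitive to the two ortho methoxy groups; elimination then gives the vinyl ether. The two hydroxyls of 2 differ sharply in hindrance, so silylation separates them, and 2 comes from quinone 1 by reduction.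

**30 from 29 and 24.** The bond between the C2 oxygen of ring E and C1 of ring F is cut. The hindered phenol 29 is joined to the unhindered boronic acid 24 by oxidative copper coupling, which leaves the ring D bromide of 29 untouched for the later union with 18.

**24 from 21, 21 from 19 and 20.** The F–G ether is made the same way from the hindered bromophenol 19 and boronic acid 20. The bromide of 21 is then turned into the boronic acid. Compound 19 serves twice, as ring F here and as ring D below.

**29 from 27, 27 from 19 and 26, 26 from 25.** The second tri-ortho ether (D–E) is cut at ring E C1. A formyl group at ring E C2 activates an ortho fluoride for substitution by the hindered phenoxide of 19 and is then converted into the C2 hydroxyl by oxidation. The aldehyde 26 comes from 25 by formylation.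

## Alternatives that were turned down

**Alternative 1:** Both ether bonds of ring D are cut, so ring D becomes a dichloride activated as the cyclopentadienylruthenium arene complex A2. The two halves are the trimer phenols A3 (rings A to C, identical with 18) and A4 (rings E to G). In the forward direction the phenoxide of A3 displaces the unhindered chloride of A2, the phenoxide of A4 displaces the chloride between the two methoxy groups, and irradiation releases the permethyl ether A1, which is the same compound as 31.
- For it: it is the most convergent plan (3 + 1 + 3). Substitution on a cationic arene complex does not depend on an electron-poor ring, and the order of the two substitutions is set by hindrance. On convergence and on the D–E bond it is at least as strong as the chosen route.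
- Against it: the second substitution is the slowest conceivable case. The chloride is flanked by two methoxy groups, the complex is already deactivated by the first aryloxy donor, and the phenoxide of A4 has a bulky ortho aryloxy group. Stoichiometric ruthenium must then be released photolytically from a tetraoxygenated arene in a molecule with six other electron-rich rings to which the metal could migrate.
- Comparison: A3 still contains ring C and the B–C ether, so this plan does not solve the hardest part of the molecule and would need the chosen ring construction anyway. The chosen route makes the D–E bond by substitution on a small aldehyde and joins 3 + 4 at an unhindered bromide. The endgame is identical, since A1 is 31.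

**Alternative 2:** The terminal phloroglucinol ring A is built from acyclic pieces. The aryloxymalonate A6 acylates both methylene carbons of the keto diester A7 under alkoxide base, closing ring A as the dicarboxylate A5 with the ring B oxygen already on C1.
- For it: the A–B ether is made by alkylating a phenol with a halomalonate, without metals and from cheap materials. On this one bond it is stronger than step 9 of the chosen route, which couples a di-ortho-substituted aryl iodide.
- Against it: A5 is a free triol diester, so hydrolysis, double decarboxylation and three methylations follow before any further coupling. The condensation uses a hindered, less electrophilic malonate whose aryloxide can be expelled.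
- Comparison: it spends the ring construction on the easiest end of the molecule. In A5 the hindered ring B oxygen is still benzylated; after its release the tri-ortho B–C ether would have to be made by coupling a 2,6-dimethoxyphenol with an ortho-oxygenated, pentaoxygenated aryl halide, the hardest bond by the weakest method. The chosen route uses its one ring construction where coupling is worst and accepts an ordinary coupling for ring A.

**Alternative 3:** Twelve aryl C–OH bonds are traced back to aryl C–CHO bonds. Formyl groups activate fluoroarenes for ether formation by substitution, giving the dodecaaldehyde A9. A single peracid oxidation followed by methanolysis of the twelve aryl formates gives the penta-O-methyl ether A8.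
- For it: all ether bonds are made without metals by a reaction that tolerates ortho substituents; the chosen route uses the same logic once, for ring E (27 to 29). Only five methyl ethers are cleaved at the end instead of seventeen, a real advantage in the final deprotection.
- Against it: twelve oxidations must all proceed with aryl migration in one molecule, and any shortfall gives mixtures of closely related polyphenols that cannot be separated. The rings become more electron-rich as the chain grows, so each later substitution is slower, and polyaldehydes are sensitive to the basic conditions. Ring C needs a difluoro dialdehyde with a methoxy group at C4 and hydrogen at C6, itself a multistep problem.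
- Comparison: the chosen route does each oxidation-state change on a small fragment, one at a time, and obtains ring C with all five oxygens in one step. It pays with a seventeen-fold demethylation at the end.

Key step: step 6

Assumption: the ether axes of 32 are taken to rotate freely, so there is no stereochemical element to set; 16, 19, 20 and 25 are taken as catalogue compounds.

## Route

Step 1
Reactants: 1 2,6-dimethoxy-1,4-benzoquinone
Product: 2 2,6-dimethoxybenzene-1,4-diol
Conditions: Na2S2O4, EtOAc/H2O, rt, Ar
Reagents that add atoms: none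
Why: Dithionite reduction of a quinone to its hydroquinone is fast in a two-phase system; the air-sensitive diol is used at once.

Step 2
Reactants: 2 2,6-dimethoxybenzene-1,4-diol
Product: 3 2,6-dimethoxy-4-{[tri(propan-2-yl)silyl]oxy}phenol
Conditions: TIPSCl (1.0 equiv), imidazole, DMF, 0 °C
Reagents that add atoms: chlorotri(propan-2-yl)silane, CC(C)[Si](Cl)(C(C)C)C(C)C
Why: Silyl ether formation; the bulky silyl chloride should take only the hydroxyl with two CH neighbours and leave the one flanked by two methoxy groups. The silyl ether has no benzylic hydrogens and shields the adjacent ring hydrogens, which matters in step 5.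

Step 3
Reactants: 3 2,6-dimethoxy-4-{[tri(propan-2-yl)silyl]oxy}phenol; 4 1,2-dibromoethane (large excess)
Product: 5 [4-(2-bromoethoxy)-3,5-dimethoxyphenoxy]tri(propan-2-yl)silane
Conditions: K2CO3, MeCN, 70 °C, Ar
Reagents that add atoms: none
Why: Williamson alkylation of a phenoxide at a primary bromide is not impeded by the two ortho methoxy groups; the excess of 4 suppresses double alkylation.

Step 4
Reactants: 5 [4-(2-bromoethoxy)-3,5-dimethoxyphenoxy]tri(propan-2-yl)silane
Product: 6 [4-(ethenyloxy)-3,5-dimethoxyphenoxy]tri(propan-2-yl)silane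
Conditions: KOtBu, THF, 0 °C to rt
Reagents that add atoms: none
Why: E2 dehydrobromination of a 2-aryloxyethyl bromide is the standard route to aryl vinyl ethers; the hindered triisopropylsilyl ether should tolerate the short exposure to tert-butoxide at low temperature.

Step 5
Reactants: 6 [4-(ethenyloxy)-3,5-dimethoxyphenoxy]tri(propan-2-yl)silane; 7 dimethyl squarate
Product: 10 racemic 4-[1-(2,6-dimethoxy-4-{[tri(propan-2-yl)silyl]oxy}phenoxy)ethenyl]-2,3-dimethoxy-4-(methoxymethoxy)cyclobut-2-en-1-one, via vinyllithium 8 (not isolated), via lithium alkoxide 9 (not isolated)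
Conditions: t-BuLi (1.0 equiv), THF, −78 to −40 °C; cannulate into 7, THF, −78 °C; then MOMCl, −78 to 0 °C
Reagents that add atoms: chloromethyl methyl ether, COCCl
Why: α-Lithiation of a vinyl ether, 1,2-addition of 8 to one carbonyl of the squarate and O-alkylation of alkoxide 9 are all known reaction types. Ring metalation is disfavoured because both positions ortho to the vinyloxy group carry methoxy groups and the remaining ring hydrogens sit beside the bulky silyloxy group. The C4 stereocentre forms without control, which does not matter because it is destroyed in step 6.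

Step 6
Reactants: 10 racemic 4-[1-(2,6-dimethoxy-4-{[tri(propan-2-yl)silyl]oxy}phenoxy)ethenyl]-2,3-dimethoxy-4-(methoxymethoxy)cyclobut-2-en-1-one
Product: 13 5-(2,6-dimethoxy-4-{[tri(propan-2-yl)silyl]oxy}phenoxy)-2,3-dimethoxy-4-(methoxymethoxy)phenol, via dienylketene 11 (not isolated), via cyclohexadienone 12 (not isolated)
Conditions: toluene (0.02 M, degassed), 110 °C, Ar
Reagents that add atoms: none
Why: Heating should open the cyclobutenone by conrotatory 4π ring opening, with the donor methoxymethoxy group at C4 turning outward and the 1-aryloxyvinyl group inward, to give the (Z)-dienylketene 11. A thermal disrotatory 6π electrocyclisation then joins the ketene carbon to the vinyl CH2 carbon, which forms the C5–C6 bond and closes the six-membered ring C as dienone 12; tautomerisation of 12 gives phenol 13. The closest known reaction type is the Moore ring expansion of 4-alkenyl-4-alkoxy- or 4-hydroxycyclobutenones from squarate esters to hydroquinones, including 1-alkoxyalkenyl cases; the aryloxy group here is a new spectator on that unit. No stereocentre is formed, and the one in racemic 10 becomes sp2. The only selectivity needed is the direction of rotation in the ring opening, and the strong outward preference of an oxygen donor at C4 secures it, which places the vinyl group next to the ketene so that closure has a single constitutional outcome. Because the C4 oxygen of 10 is capped, ring C emerges with the C2 oxygen protected, the C5 oxygen free and the hindered ring B oxygen already on C1.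

Step 7
Reactants: 13 5-(2,6-dimethoxy-4-{[tri(propan-2-yl)silyl]oxy}phenoxy)-2,3-dimethoxy-4-(methoxymethoxy)phenol
Product: 14 {3,5-dimethoxy-4-[3,4,5-trimethoxy-2-(methoxymethoxy)phenoxy]phenoxy}tri(propan-2-yl)silane
Conditions: MeI, K2CO3, acetone, rt
Reagents that add atoms: iodomethane, CI
Why: Williamson methylation of the only free phenol, which has a CH neighbour and reacts readily; the silyl ether and the acetal are stable to carbonate in acetone.

Step 8
Reactants: 14 {3,5-dimethoxy-4-[3,4,5-trimethoxy-2-(methoxymethoxy)phenoxy]phenoxy}tri(propan-2-yl)silane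
Product: 15 3,5-dimethoxy-4-[3,4,5-trimethoxy-2-(methoxymethoxy)phenoxy]phenol
Conditions: TBAF, AcOH, THF, 0 °C
Reagents that add atoms: none
Why: Fluoride cleavage of an aryl silyl ether; acetic acid buffers the phenoxide, and the methoxymethyl ether is inert to fluoride.

Step 9
Reactants: 15 3,5-dimethoxy-4-[3,4,5-trimethoxy-2-(methoxymethoxy)phenoxy]phenol; 16 2-iodo-1,3,5-trimethoxybenzene (2 equiv)
Product: 17 2-{3,5-dimethoxy-4-[3,4,5-trimethoxy-2-(methoxymethoxy)phenoxy]phenoxy}-1,3,5-trimethoxybenzene
Conditions: CuI (20 mol %), picolinic acid (40 mol %), K3PO4, DMSO, 110 °C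
Reagents that add atoms: none
Why: Ligand-accelerated Ullmann diaryl ether synthesis between an unhindered phenol and an aryl iodide. The iodide is di-ortho-substituted and electron-rich, so it is used in excess at the dimer stage.

Step 10
Reactants: 17 2-{3,5-dimethoxy-4-[3,4,5-trimethoxy-2-(methoxymethoxy)phenoxy]phenoxy}-1,3,5-trimethoxybenzene
Product: 18 6-[2,6-dimethoxy-4-(2,4,6-trimethoxyphenoxy)phenoxy]-2,3,4-trimethoxyphenol
Conditions: conc. HCl (cat.), MeOH, 40 °C
Reagents that add atoms: none
Why: Acid-catalysed methanolysis of the methoxymethyl acetal frees the C2 hydroxyl of ring C; methyl and diaryl ethers are inert to dilute acid.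

Step 11
Reactants: 19 4-bromo-2,6-dimethoxyphenol; 20 (3,4,5-trimethoxyphenyl)boronic acid (2 equiv)
Product: 21 5-(4-bromo-2,6-dimethoxyphenoxy)-1,2,3-trimethoxybenzene
Conditions: Cu(OAc)2 (2 equiv), pyridine, 4 Å molecular sieves, CH2Cl2, rt, air
Reagents that add atoms: none
Why: Chan–Lam coupling of a phenol with an arylboronic acid proceeds at room temperature, accepts 2,6-disubstituted phenols and leaves the aryl bromide untouched.

Step 12
Reactants: 21 5-(4-bromo-2,6-dimethoxyphenoxy)-1,2,3-trimethoxybenzene
Product: 24 [3,5-dimethoxy-4-(3,4,5-trimethoxyphenoxy)phenyl]boronic acid, via aryllithium 22 (not isolated), via lithium borate 23 (not isolated)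
Conditions: n-BuLi, THF, −78 °C; B(OiPr)3, −78 °C to rt; then 1 M HCl
Reagents that add atoms: triisopropyl borate, CC(C)OB(OC(C)C)OC(C)C; water, O
Why: Bromine–lithium exchange at low temperature is faster than any ring deprotonation; trapping with the borate and acidic hydrolysis give the boronic acid.

Step 13
Reactants: 25 1-fluoro-3,5-dimethoxybenzene
Product: 26 2-fluoro-4,6-dimethoxybenzaldehyde
Conditions: POCl3, DMF, 0 to 70 °C; then H2O
Reagents that add atoms: N,N-dimethylformamide, CN(C)C=O; water, O
Why: Vilsmeier–Haack formylation should favour the two equivalent positions that are ortho to one methoxy group and para to the other over the crowded position between the two methoxy groups. The minor regioisomer is removed by crystallisation or chromatography.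

Step 14
Reactants: 19 4-bromo-2,6-dimethoxyphenol; 26 2-fluoro-4,6-dimethoxybenzaldehyde
Product: 27 2-(4-bromo-2,6-dimethoxyphenoxy)-4,6-dimethoxybenzaldehyde
Conditions: K2CO3, DMSO, 120 °C
Reagents that add atoms: none
Why: Nucleophilic aromatic substitution of a fluoride ortho to a formyl group; the addition–elimination pathway tolerates the two ortho methoxy groups of the phenoxide far better than a metal-mediated coupling would. The methoxy groups of 26 are meta to the site of attack and do not destabilise the anionic intermediate.

Step 15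
Reactants: 27 2-(4-bromo-2,6-dimethoxyphenoxy)-4,6-dimethoxybenzaldehyde
Product: 29 2-(4-bromo-2,6-dimethoxyphenoxy)-4,6-dimethoxyphenol, via aryl formate 28 (not isolated)
Conditions: mCPBA, CH2Cl2, 0 °C to rt; aq. NaHCO3 wash; then K2CO3 (cat.), MeOH, rt, Ar
Reagents that add atoms: 3-chloroperoxybenzoic acid, OOC(=O)c1cccc(Cl)c1
Why: Baeyer–Villiger (Dakin-type) oxidation; a 2,4,6-trioxygenated aryl group migrates in preference to hydride, and the formate is cleaved by methanolysis. This places the C2 hydroxyl of ring E exactly where the activating formyl group stood.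

Step 16
Reactants: 29 2-(4-bromo-2,6-dimethoxyphenoxy)-4,6-dimethoxyphenol; 24 [3,5-dimethoxy-4-(3,4,5-trimethoxyphenoxy)phenyl]boronic acid (2 equiv)
Product: 30 5-bromo-2-{2-[3,5-dimethoxy-4-(3,4,5-trimethoxyphenoxy)phenoxy]-3,5-dimethoxyphenoxy}-1,3-dimethoxybenzene
Conditions: Cu(OAc)2 (2 equiv), pyridine, 4 Å molecular sieves, CH2Cl2, rt, air
Reagents that add atoms: none
Why: Chan–Lam coupling of the hindered phenol with an unhindered boronic acid; the ring D bromide does not react under these oxidative conditions and is kept for step 17.

Step 17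
Reactants: 18 6-[2,6-dimethoxy-4-(2,4,6-trimethoxyphenoxy)phenoxy]-2,3,4-trimethoxyphenol; 30 5-bromo-2-{2-[3,5-dimethoxy-4-(3,4,5-trimethoxyphenoxy)phenoxy]-3,5-dimethoxyphenoxy}-1,3-dimethoxybenzene
Product: 31 heptadeca-O-methyl ether of 32 (rings A to G with every hydroxyl as methoxy)
Conditions: CuI (20 mol %), picolinic acid (40 mol %), K3PO4, DMSO, 110 °C, Ar
Reagents that add atoms: none
Why: Ullmann diaryl ether synthesis in its favourable polarity: the hindered oxygen is the nucleophile and the bromide sits on a carbon with two CH neighbours.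

Step 18
Reactants: 31 heptadeca-O-methyl ether of 32
Product: 32 CNP0351377.0 (the heptamer with seventeen free hydroxyls)
Conditions: BBr3 (excess), CH2Cl2, −78 °C to rt, Ar; then H2O, 0 °C; reversed-phase purification under Ar
Reagents that add atoms: none
Why: Lewis-acid cleavage of aryl methyl ethers; BBr3 attacks the sp3 O–CH3 bond and leaves diaryl ethers intact. Work-up stays acidic and oxygen-free to protect the vicinal triol rings C and G.

## Compound list

1 | 2,6-dimethoxy-1,4-benzoquinone | COC1=CC(=O)C=C(OC)C1=O | starting material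
2 | 2,6-dimethoxybenzene-1,4-diol | COc1cc(O)cc(OC)c1O | intermediate
3 | 2,6-dimethoxy-4-{[tri(propan-2-yl)silyl]oxy}phenol | COc1cc(O[Si](C(C)C)(C(C)C)C(C)C)cc(OC)c1O | intermediate
4 | 1,2-dibromoethane | BrCCBr | starting material
5 | [4-(2-bromoethoxy)-3,5-dimethoxyphenoxy]tri(propan-2-yl)silane | COc1cc(O[Si](C(C)C)(C(C)C)C(C)C)cc(OC)c1OCCBr | intermediate
6 | [4-(ethenyloxy)-3,5-dimethoxyphenoxy]tri(propan-2-yl)silane | COc1cc(O[Si](C(C)C)(C(C)C)C(C)C)cc(OC)c1OC=C | intermediate
7 | dimethyl squarate (3,4-dimethoxycyclobut-3-ene-1,2-dione) | COC1=C(OC)C(=O)C1=O | starting material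
8 | [1-(2,6-dimethoxy-4-{[tri(propan-2-yl)silyl]oxy}phenoxy)ethenyl]lithium | [Li]C(=C)Oc1c(OC)cc(O[Si](C(C)C)(C(C)C)C(C)C)cc1OC | intermediate (not isolated)
9 | racemic lithium 1-[1-(2,6-dimethoxy-4-{[tri(propan-2-yl)silyl]oxy}phenoxy)ethenyl]-2,3-dimethoxy-4-oxocyclobut-2-en-1-olate | [Li+].[O-]C1(C(=C)Oc2c(OC)cc(O[Si](C(C)C)(C(C)C)C(C)C)cc2OC)C(OC)=C(OC)C1=O | intermediate (not isolated)
10 | racemic 4-[1-(2,6-dimethoxy-4-{[tri(propan-2-yl)silyl]oxy}phenoxy)ethenyl]-2,3-dimethoxy-4-(methoxymethoxy)cyclobut-2-en-1-one | COCOC1(C(=C)Oc2c(OC)cc(O[Si](C(C)C)(C(C)C)C(C)C)cc2OC)C(OC)=C(OC)C1=O | intermediate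
11 | (3Z)-5-(2,6-dimethoxy-4-{[tri(propan-2-yl)silyl]oxy}phenoxy)-2,3-dimethoxy-4-(methoxymethoxy)hexa-1,3,5-trien-1-one | O=C=C(OC)/C(OC)=C(OCOC)\C(=C)Oc1c(OC)cc(O[Si](C(C)C)(C(C)C)C(C)C)cc1OC | intermediate (not isolated)
12 | 5-(2,6-dimethoxy-4-{[tri(propan-2-yl)silyl]oxy}phenoxy)-2,3-dimethoxy-4-(methoxymethoxy)cyclohexa-2,4-dien-1-one | COCOC1=C(Oc2c(OC)cc(O[Si](C(C)C)(C(C)C)C(C)C)cc2OC)CC(=O)C(OC)=C1OC | intermediate (not isolated)
13 | 5-(2,6-dimethoxy-4-{[tri(propan-2-yl)silyl]oxy}phenoxy)-2,3-dimethoxy-4-(methoxymethoxy)phenol | COCOc1c(Oc2c(OC)cc(O[Si](C(C)C)(C(C)C)C(C)C)cc2OC)cc(O)c(OC)c1OC | intermediate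
14 | {3,5-dimethoxy-4-[3,4,5-trimethoxy-2-(methoxymethoxy)phenoxy]phenoxy}tri(propan-2-yl)silane | COCOc1c(Oc2c(OC)cc(O[Si](C(C)C)(C(C)C)C(C)C)cc2OC)cc(OC)c(OC)c1OC | intermediate
15 | 3,5-dimethoxy-4-[3,4,5-trimethoxy-2-(methoxymethoxy)phenoxy]phenol | COCOc1c(Oc2c(OC)cc(O)cc2OC)cc(OC)c(OC)c1OC | intermediate
16 | 2-iodo-1,3,5-trimethoxybenzene | COc1cc(OC)c(I)c(OC)c1 | starting material
17 | 2-{3,5-dimethoxy-4-[3,4,5-trimethoxy-2-(methoxymethoxy)phenoxy]phenoxy}-1,3,5-trimethoxybenzene | COCOc1c(Oc2c(OC)cc(Oc3c(OC)cc(OC)cc3OC)cc2OC)cc(OC)c(OC)c1OC | intermediate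
18 | 6-[2,6-dimethoxy-4-(2,4,6-trimethoxyphenoxy)phenoxy]-2,3,4-trimethoxyphenol | Oc1c(Oc2c(OC)cc(Oc3c(OC)cc(OC)cc3OC)cc2OC)cc(OC)c(OC)c1OC | intermediate
19 | 4-bromo-2,6-dimethoxyphenol | Oc1c(OC)cc(Br)cc1OC | starting material
20 | (3,4,5-trimethoxyphenyl)boronic acid | COc1cc(B(O)O)cc(OC)c1OC | starting material
21 | 5-(4-bromo-2,6-dimethoxyphenoxy)-1,2,3-trimethoxybenzene | COc1cc(Oc2c(OC)cc(Br)cc2OC)cc(OC)c1OC | intermediate
22 | [3,5-dimethoxy-4-(3,4,5-trimethoxyphenoxy)phenyl]lithium | [Li]c1cc(OC)c(Oc2cc(OC)c(OC)c(OC)c2)c(OC)c1 | intermediate (not isolated)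
23 | lithium [3,5-dimethoxy-4-(3,4,5-trimethoxyphenoxy)phenyl]tri(propan-2-yloxy)borate | [Li+].CC(C)O[B-](OC(C)C)(OC(C)C)c1cc(OC)c(Oc2cc(OC)c(OC)c(OC)c2)c(OC)c1 | intermediate (not isolated)
24 | [3,5-dimethoxy-4-(3,4,5-trimethoxyphenoxy)phenyl]boronic acid | COc1cc(Oc2c(OC)cc(B(O)O)cc2OC)cc(OC)c1OC | intermediate
25 | 1-fluoro-3,5-dimethoxybenzene | COc1cc(F)cc(OC)c1 | starting material
26 | 2-fluoro-4,6-dimethoxybenzaldehyde | COc1cc(F)c(C=O)c(OC)c1 | intermediate
27 | 2-(4-bromo-2,6-dimethoxyphenoxy)-4,6-dimethoxybenzaldehyde | COc1cc(Oc2c(OC)cc(Br)cc2OC)c(C=O)c(OC)c1 | intermediate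
28 | 2-(4-bromo-2,6-dimethoxyphenoxy)-4,6-dimethoxyphenyl formate | COc1cc(Oc2c(OC)cc(Br)cc2OC)c(OC=O)c(OC)c1 | intermediate (not isolated)
29 | 2-(4-bromo-2,6-dimethoxyphenoxy)-4,6-dimethoxyphenol | COc1cc(Oc2c(OC)cc(Br)cc2OC)c(O)c(OC)c1 | intermediate
30 | 5-bromo-2-{2-[3,5-dimethoxy-4-(3,4,5-trimethoxyphenoxy)phenoxy]-3,5-dimethoxyphenoxy}-1,3-dimethoxybenzene | COc1cc(Oc2c(OC)cc(Br)cc2OC)c(Oc2cc(OC)c(Oc3cc(OC)c(OC)c(OC)c3)c(OC)c2)c(OC)c1 | intermediate
31 | heptadeca-O-methyl ether of 32 | COc1cc(OC)c(Oc2cc(OC)c(Oc3cc(OC)c(OC)c(OC)c3Oc3cc(OC)c(Oc4cc(OC)cc(OC)c4Oc4cc(OC)c(Oc5cc(OC)c(OC)c(OC)c5)c(OC)c4)c(OC)c3)c(OC)c2)c(OC)c1 | intermediate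
32 | CNP0351377.0 | Oc1cc(O)c(Oc2cc(O)c(Oc3cc(O)c(O)c(O)c3Oc3cc(O)c(Oc4cc(O)cc(O)c4Oc4cc(O)c(Oc5cc(O)c(O)c(O)c5)c(O)c4)c(O)c3)c(O)c2)c(O)c1 | target

## Step count and least certain steps

Total step count: 18. Longest linear sequence: 12 steps (steps 1 to 10, then 17 and 18, from 1 to 32). The branch to bromide 30 takes six steps (11 to 16).

**Step 6 (key step).** The ketene 11 may be consumed by intermolecular capture (dimerisation, traces of water) or the aryloxyvinyl unit may fragment before ring closure, because the bulky 2,6-dimethoxyaryl group on the internal vinyl carbon raises the barrier to the s-cis geometry that the 6π closure needs. The fallback gives up the ring construction and makes the B–C ether by coupling; it sets out from 2 and comes back at 15.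
- Benzylation of 2 at its unhindered hydroxyl (BnBr, K2CO3, acetone) gives 4-(benzyloxy)-2,6-dimethoxyphenol F1.
- In parallel, purchased 2,3,4-trimethoxyphenol F2 is brominated ortho to its hydroxyl (NBS, MeCN, 0 °C) to 6-bromo-2,3,4-trimethoxyphenol F3, which is capped (MOMCl, iPr2NEt, CH2Cl2) as 1-bromo-3,4,5-trimethoxy-2-(methoxymethoxy)benzene F4.
- Ullmann coupling of F1 with F4 (CuI, picolinic acid, K3PO4, DMSO, 110 °C) gives 5-(benzyloxy)-1,3-dimethoxy-2-[3,4,5-trimethoxy-2-(methoxymethoxy)phenoxy]benzene F5, and hydrogenolysis (H2, Pd/C, EtOAc) gives 15.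
- This forms the tri-ortho ether by the less favourable coupling, but every reaction type in it is established.

**Step 5.** Metalation may go to ring B in competition with the α-vinyl position, the lithiated vinyl ether may expel the aryloxide, or the hindered tertiary alkoxide 9 may be capped incompletely before it rearranges on warming. The fallback generates 8 by halogen–metal exchange, not by deprotonation; it sets out from 3 and comes back at 8.
- The potassium salt of 3 (KH, THF) is added to trichloroethylene to give {4-[(E)-1,2-dichloroethenoxy]-3,5-dimethoxyphenoxy}tri(propan-2-yl)silane F6.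
- n-BuLi (2 equiv, −78 °C) and a proton quench give [4-(ethynyloxy)-3,5-dimethoxyphenoxy]tri(propan-2-yl)silane F7.
- Markovnikov addition of one equivalent of dry HBr (CH2Cl2, −78 °C) gives {4-[(1-bromoethenyl)oxy]-3,5-dimethoxyphenoxy}tri(propan-2-yl)silane F8.
- Bromine–lithium exchange (t-BuLi, 2 equiv, THF, −78 °C) gives 8, which is added to 7 and capped as in step 5.

**Step 9.** Oxidative addition of the di-ortho-methoxy, electron-rich iodide 16 to copper is slow, so reduction of the iodide and oxidative degradation of the phenoxide of 15 may outrun ether formation. The fallback makes the A–B ether by addition–elimination and installs the last ring A oxygen afterwards; it sets out from 15 and comes back at 17.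
- Substitution of the fluoride of 2-fluoro-3,5-dimethoxybenzaldehyde F9 by the phenoxide of 15 (K2CO3, DMF, 110 °C) gives 2-{3,5-dimethoxy-4-[3,4,5-trimethoxy-2-(methoxymethoxy)phenoxy]phenoxy}-3,5-dimethoxybenzaldehyde F10.
- Baeyer–Villiger oxidation (mCPBA, CH2Cl2) gives 2-{3,5-dimethoxy-4-[3,4,5-trimethoxy-2-(methoxymethoxy)phenoxy]phenoxy}-3,5-dimethoxyphenyl formate F11.
- Methanolysis (K2CO3, MeOH) gives 2-{3,5-dimethoxy-4-[3,4,5-trimethoxy-2-(methoxymethoxy)phenoxy]phenoxy}-3,5-dimethoxyphenol F12, and methylation (MeI, K2CO3, acetone) gives 17.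

**Step 17.** The coupling joins two large partners at nearly equimolar ratio, and the oxygen of 18 is flanked by an aryloxy and a methoxy group, so the reaction may stall and leave reduction of the bromide as the main pathway on prolonged heating. The fallback changes the electrophile class and the mechanism; it sets out from 30 and comes back at 31.
- Bromide 30 is converted (n-BuLi, THF, −78 °C; B(OiPr)3; 1 M HCl) into (4-{2-[3,5-dimethoxy-4-(3,4,5-trimethoxyphenoxy)phenoxy]-3,5-dimethoxyphenoxy}-3,5-dimethoxyphenyl)boronic acid F13.
- F13 is joined to 18 by Chan–Lam coupling (Cu(OAc)2, pyridine, 4 Å molecular sieves, CH2Cl2, rt, air) to give 31, as in steps 11 and 16.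

**Step 18.** Cleavage of seventeen ethers may stop short, because boron chelates between adjacent oxygens slow the last cleavages, and the product may oxidise at the vicinal triol rings C and G during work-up and chromatography. The fallback isolates the product through a stable derivative; it sets out from 31 and comes back at 32.
- After the BBr3 treatment the crude polyphenol is acetylated (Ac2O, pyridine) to the heptadecaacetate of 32 F14, which is air-stable and can be separated on silica from partly methylated material.
- Acid methanolysis (HCl in degassed MeOH, rt) then releases 32 without exposure to base.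

## Further compounds

F1 | step 6 | 4-(benzyloxy)-2,6-dimethoxyphenol | COc1cc(OCc2ccccc2)cc(OC)c1O
F2 | step 6 | 2,3,4-trimethoxyphenol | COc1ccc(O)c(OC)c1OC
F3 | step 6 | 6-bromo-2,3,4-trimethoxyphenol | COc1cc(Br)c(O)c(OC)c1OC
F4 | step 6 | 1-bromo-3,4,5-trimethoxy-2-(methoxymethoxy)benzene | COCOc1c(Br)cc(OC)c(OC)c1OC
F5 | step 6 | 5-(benzyloxy)-1,3-dimethoxy-2-[3,4,5-trimethoxy-2-(methoxymethoxy)phenoxy]benzene | COCOc1c(Oc2c(OC)cc(OCc3ccccc3)cc2OC)cc(OC)c(OC)c1OC
F6 | step 5 | {4-[(E)-1,2-dichloroethenoxy]-3,5-dimethoxyphenoxy}tri(propan-2-yl)silane | Cl/C=C(/Cl)Oc1c(OC)cc(O[Si](C(C)C)(C(C)C)C(C)C)cc1OC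
F7 | step 5 | [4-(ethynyloxy)-3,5-dimethoxyphenoxy]tri(propan-2-yl)silane | C#COc1c(OC)cc(O[Si](C(C)C)(C(C)C)C(C)C)cc1OC
F8 | step 5 | {4-[(1-bromoethenyl)oxy]-3,5-dimethoxyphenoxy}tri(propan-2-yl)silane | C=C(Br)Oc1c(OC)cc(O[Si](C(C)C)(C(C)C)C(C)C)cc1OC
F9 | step 9 | 2-fluoro-3,5-dimethoxybenzaldehyde | COc1cc(OC)c(F)c(C=O)c1
F10 | step 9 | 2-{3,5-dimethoxy-4-[3,4,5-trimethoxy-2-(methoxymethoxy)phenoxy]phenoxy}-3,5-dimethoxybenzaldehyde | COCOc1c(Oc2c(OC)cc(Oc3c(OC)cc(OC)cc3C=O)cc2OC)cc(OC)c(OC)c1OC
F11 | step 9 | 2-{3,5-dimethoxy-4-[3,4,5-trimethoxy-2-(methoxymethoxy)phenoxy]phenoxy}-3,5-dimethoxyphenyl formate | COCOc1c(Oc2c(OC)cc(Oc3c(OC)cc(OC)cc3OC=O)cc2OC)cc(OC)c(OC)c1OC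
F12 | step 9 | 2-{3,5-dimethoxy-4-[3,4,5-trimethoxy-2-(methoxymethoxy)phenoxy]phenoxy}-3,5-dimethoxyphenol | COCOc1c(Oc2c(OC)cc(Oc3c(OC)cc(OC)cc3O)cc2OC)cc(OC)c(OC)c1OC
F13 | step 17 | (4-{2-[3,5-dimethoxy-4-(3,4,5-trimethoxyphenoxy)phenoxy]-3,5-dimethoxyphenoxy}-3,5-dimethoxyphenyl)boronic acid | OB(O)c1cc(OC)c(Oc2cc(OC)cc(OC)c2Oc2cc(OC)c(Oc3cc(OC)c(OC)c(OC)c3)c(OC)c2)c(OC)c1
F14 | step 18 | heptadecaacetate of 32 | CC(=O)Oc1cc(OC(C)=O)c(Oc2cc(OC(C)=O)c(Oc3cc(OC(C)=O)c(OC(C)=O)c(OC(C)=O)c3Oc3cc(OC(C)=O)c(Oc4cc(OC(C)=O)cc(OC(C)=O)c4Oc4cc(OC(C)=O)c(Oc5cc(OC(C)=O)c(OC(C)=O)c(OC(C)=O)c5)c(OC(C)=O)c4)c(OC(C)=O)c3)c(OC(C)=O)c2)c(OC(C)=O)c1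
A1 | alternative 1 | heptadeca-O-methyl ether of the target (identical with 31) | COc1cc(OC)c(Oc2cc(OC)c(Oc3cc(OC)c(OC)c(OC)c3Oc3cc(OC)c(Oc4cc(OC)cc(OC)c4Oc4cc(OC)c(Oc5cc(OC)c(OC)c(OC)c5)c(OC)c4)c(OC)c3)c(OC)c2)c(OC)c1
A2 | alternative 1 | (cyclopentadienyl)(2,5-dichloro-1,3-dimethoxybenzene)ruthenium hexafluorophosphate | COc1cc(Cl)cc(OC)c1Cl.[cH-]1cccc1.[Ru+2].F[P-](F)(F)(F)(F)F
A3 | alternative 1 | 6-[2,6-dimethoxy-4-(2,4,6-trimethoxyphenoxy)phenoxy]-2,3,4-trimethoxyphenol (identical with 18) | Oc1c(Oc2c(OC)cc(Oc3c(OC)cc(OC)cc3OC)cc2OC)cc(OC)c(OC)c1OC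
A4 | alternative 1 | 2-[3,5-dimethoxy-4-(3,4,5-trimethoxyphenoxy)phenoxy]-3,5-dimethoxyphenol | Oc1cc(OC)cc(OC)c1Oc1cc(OC)c(Oc2cc(OC)c(OC)c(OC)c2)c(OC)c1
A5 | alternative 2 | diethyl 5-[4-(benzyloxy)-3,5-dimethoxyphenoxy]-2,4,6-trihydroxybenzene-1,3-dicarboxylate | CCOC(=O)c1c(O)c(C(=O)OCC)c(O)c(Oc2cc(OC)c(OCc3ccccc3)c(OC)c2)c1O
A6 | alternative 2 | diethyl 2-[4-(benzyloxy)-3,5-dimethoxyphenoxy]propanedioate | CCOC(=O)C(Oc1cc(OC)c(OCc2ccccc2)c(OC)c1)C(=O)OCC
A7 | alternative 2 | diethyl 3-oxopentanedioate | CCOC(=O)CC(=O)CC(=O)OCC
A8 | alternative 3 | penta-O-methyl ether of the target (methyl on ring A C4, ring C C4 and the three ring G oxygens) | COc1cc(O)c(Oc2cc(O)c(Oc3cc(O)c(OC)c(O)c3Oc3cc(O)c(Oc4cc(O)cc(O)c4Oc4cc(O)c(Oc5cc(OC)c(OC)c(OC)c5)c(O)c4)c(O)c3)c(O)c2)c(O)c1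
A9 | alternative 3 | dodecaaldehyde corresponding to A8 with a formyl group in place of each free hydroxyl | COc1cc(C=O)c(Oc2cc(C=O)c(Oc3cc(C=O)c(OC)c(C=O)c3Oc3cc(C=O)c(Oc4cc(C=O)cc(C=O)c4Oc4cc(C=O)c(Oc5cc(OC)c(OC)c(OC)c5)c(C=O)c4)c(C=O)c3)c(C=O)c2)c(C=O)c1
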